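**Retrosynthetic overview**

1. Target 19 comes from silyl ketal 18 by fluoride. Ring B of 18 is made aromatic from the cyclohexenone of 14 through an α'-selenide.
2. The strategy rests on the six-membered ketal ring C4–O2'–C2'–C1'–C2–C3 (a 2,6-dioxabicyclo[3.3.1]nonane). In it, C2 and C4 of ring C act as a 1,3-dielectrophile and C1'/O2' of ring B as a carbon–oxygen dinucleophile.
3. Key disconnection (C2–C1' and C4–O2'): the 4-silyloxybenzopyrylium ion from chromone 9 plus silyl enol ether 11 of cyclohexane-1,3-dione. The dione has one nucleophilic carbon and two equivalent oxygens, so the regiochemical question a resorcinol would raise does not arise. A chiral squaramide–triflate ion pair sets C2 and the bridge fixes C4.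
4. Chromone 9 comes from chromene acetophenone 7 (amide acetal, then acid). Ketone 7 comes from C3-prenylation of 1, then a propargyl ether and Claisen/electrocyclisation at the only free ortho carbon.
5. Ring order: ring A (bought), dimethylpyran ring (step 3), pyranone ring C (step 4), ketal ring (step 6), ring B made aromatic (step 8).

Key step: step 6

**Remarks on the chemistry**

- Flavonoid numbering is used: O1, C2, C3, C4, C4a, C5–C8, C8a for rings C and A; C1'–C6' for ring B; O2' is the oxygen on C2'.
- Assumption: the sense of induction of the squaramide in step 6 cannot be assigned beforehand. It is assumed that one antipode of the catalyst delivers the (2R) adduct, and the route is written with that antipode. Both antipodes are equally accessible from enantiopure tert-leucine and arylpyrrolidine.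
- The geometry at C4 is the same in 14–19. Its descriptor is S in the silyl ketals (O–Si outranks O–C) and R in 19.

**Route**

Step 1
Reactants: 1 2,4-dihydroxy-6-methoxyacetophenone; 2 prenyl bromide (1-bromo-3-methylbut-2-ene)
Product: 3 1-[2,4-dihydroxy-6-methoxy-3-(3-methylbut-2-en-1-yl)phenyl]ethan-1-one
Conditions: KOH (10% aq), 0 °C to rt
Reagents that add atoms: none
Why: Phenoxide C-alkylation (nuclear prenylation) in water, where the dianion of 1 is solvated at oxygen and should react with the allylic bromide on carbon, chiefly at C3 between the two phenoxide oxygens; the C5 isomer, O-prenyl ethers and doubly prenylated material are expected by-products to be removed by chromatography.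

Step 2
Reactants: 3 1-[2,4-dihydroxy-6-methoxy-3-(3-methylbut-2-en-1-yl)phenyl]ethan-1-one; 4 3-chloro-3-methylbut-1-yne
Product: 5 1-[2-hydroxy-6-methoxy-3-(3-methylbut-2-en-1-yl)-4-(2-methylbut-3-yn-2-yloxy)phenyl]ethan-1-one
Conditions: DBU, CuCl2·2H2O (1 mol %), MeCN, 0 °C
Reagents that add atoms: none
Why: Copper-catalysed O-propargylation (Williamson-type etherification with a tertiary propargylic chloride) should take place at the free 4-OH, because the 2-OH is held in the hydrogen bond to the acetyl group.

Step 3
Reactants: 5 1-[2-hydroxy-6-methoxy-3-(3-methylbut-2-en-1-yl)-4-(2-methylbut-3-yn-2-yloxy)phenyl]ethan-1-one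
Product: 7 1-[7-hydroxy-5-methoxy-2,2-dimethyl-8-(3-methylbut-2-en-1-yl)-2H-chromen-6-yl]ethan-1-one, via ortho-allenylphenol 6 (not isolated)
Conditions: PhNEt2, 160 °C
Reagents that add atoms: none
Why: Aromatic propargyl Claisen rearrangement to C5, the only free ortho carbon (C3 carries the prenyl group), then enolisation to 6, [1,5]-hydrogen shift and oxa-6π-electrocyclisation, the standard thermal route to 2,2-dimethyl-2H-chromenes.

Step 4
Reactants: 7 1-[7-hydroxy-5-methoxy-2,2-dimethyl-8-(3-methylbut-2-en-1-yl)-2H-chromen-6-yl]ethan-1-one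
Product: 9 5-methoxy-8,8-dimethyl-10-(3-methylbut-2-en-1-yl)-4H,8H-pyrano[3,2-g]chromen-4-one (5-methoxy-8-prenyl-6,7-(2,2-dimethylpyrano)chromone), via enaminone 8 (not isolated)
Conditions: Me2NCH(OMe)2, toluene, 100 °C; concentrate; then HCl (2 M aq), CH2Cl2, rt
Reagents that add atoms: N,N-dimethylformamide dimethyl acetal, COC(OC)N(C)C
Why: Condensation of the acetyl CH3 with the amide acetal gives the enaminone, and acid-promoted conjugate addition of the neighbouring phenol with loss of Me2NH closes ring C (the enaminone route to 2,3-unsubstituted chromones); dilute acid at room temperature should leave the prenyl and chromene double bonds unprotonated.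

Step 5
Reactants: 10 cyclohexane-1,3-dione
Product: 11 3-(trimethylsilyloxy)cyclohex-2-en-1-one
Conditions: Me3SiCl, Et3N, THF, rt; filtration and distillation under exclusion of moisture
Reagents that add atoms: chlorotrimethylsilane, C[Si](C)(C)Cl
Why: O-silylation of the enol form of the 1,3-dione (silyl enol ether formation) should give the vinylogous silyl ester, whose only nucleophilic carbon is C2 of the dione.

Step 6
Reactants: 9 5-methoxy-8-prenyl-6,7-(2,2-dimethylpyrano)chromone; 11 3-(trimethylsilyloxy)cyclohex-2-en-1-one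
Product: 14 (2R,4S)-bridged silyl ketal: 4-(tert-butyldimethylsilyloxy)-5-methoxy-8-prenyl-6,7-(2,2-dimethylpyrano)chroman whose C2 is bonded to C1' and whose C4 is bonded to the enol ether oxygen O2' of a 6'-oxocyclohex-1'-ene ring B, via 4-silyloxybenzopyrylium triflate 12 (not isolated), via 2H-chromene silyl enol ether 13 (not isolated)
Conditions: t-BuMe2SiOTf (1.2 equiv), 2,6-di-tert-butyl-4-methylpyridine (0.2 equiv), toluene, 40 °C; then 11 (1.5 equiv), 3-{[3,5-bis(trifluoromethyl)phenyl]amino}-4-({3,3-dimethyl-1-oxo-1-[2-(phenanthren-9-yl)pyrrolidin-1-yl]butan-2-yl}amino)cyclobut-3-ene-1,2-dione (10 mol %; the unlike diastereomer, as the enantiomer that furnishes (2R)-13), toluene/t-BuOMe, −78 to −30 °C; Et3N, then NaHCO3 (aq)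
Reagents that add atoms: tert-butyldimethylsilyl trifluoromethanesulfonate, CC(C)(C)[Si](C)(C)OS(=O)(=O)C(F)(F)F
Why: Proposed new method: O-silylation of the chromone carbonyl should give the benzopyrylium triflate 12, whose triflate is held by the two N–H bonds of the squaramide, so that 11 attacks C2 of the cation inside a chiral ion pair (Mukaiyama-type addition forming C2–C1') and loses Me3SiOTf to give the 2H-chromene silyl enol ether 13. The closest known reactions are additions of silyl enol ethers and silyl ketene acetals to 4-silyloxybenzopyrylium triflates, including enantioselective anion-binding variants, and the [3+3] ketal annulation of benzopyrylium salts with 1,3-diones to dioxabicyclo[3.3.1]nonanes; new here are the cyclic dione silyl enol ether as nucleophile and the capture at C4. The acidic enol proton of the dione unit, relayed by the pyridinium triflate, should protonate C3 of the electron-rich silyl enol ether, and the C4 silyloxocarbenium ion, stabilised by the oxygens on C5, C7 and C8a, is then closed by the enol oxygen in a 6-exo-trig attack that forms C4–O2' and the ketal ring. C2 is set by the catalyst through the chiral ion pair, whereas C4 is set by the substrate, because the O2'–C2'–C1' bridge can span C2 and C4 on one face only. The step needs C2 over C4 attack on the cation (C4 carries the silyloxy group and is screened by the peri 5-methoxy group), carbon over oxygen attack of the dinucleophile (secured by O-silylation of the dione) and survival of the prenyl and chromene double bonds (secured by the hindered pyridine, which keeps free TfOH low).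

Step 7
Reactants: 14 (2R,4S)-bridged silyl ketal with tetrahydro ring B
Product: 15 5'-(phenylselanyl) derivative of 14 (SePh on the CH next to the ring B ketone, mixture of C5' epimers)
Conditions: LiN(i-Pr)2 (commercial solution), THF, −78 °C; then PhSeCl, −78 °C
Reagents that add atoms: benzeneselenenyl chloride, Cl[Se]c1ccccc1
Why: Kinetic deprotonation of the vinylogous ester at the α'-CH2 next to the ketone and α-selenenylation of the lithium enolate, which at −78 °C should be far faster than addition of PhSeCl to the two alkenes; the new C–Se stereocentre is of no consequence because it is removed in step 8.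

Step 8
Reactants: 15 5'-(phenylselanyl) silyl ketal
Product: 18 (2R,4S)-silyl ketal phenol (ring B aromatic, free 6'-OH, O2' bonded to C4, 4-OSi(t-Bu)Me2), via selenoxide 16 (not isolated), via cyclohexadienone 17 (not isolated)
Conditions: 3-ClC6H4CO3H (1.0 equiv), CH2Cl2, −78 °C; then i-Pr2NH, −78 °C to rt
Reagents that add atoms: none
Why: Selenide oxidation at −78 °C (faster than alkene epoxidation) and selenoxide syn-elimination on warming should give the cross-conjugated dienone 17, which tautomerises to the phenol and so aromatises ring B; the ketal is untouched, so C2 and C4 keep their configuration.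

Step 9
Reactants: 18 (2R,4S)-silyl ketal phenol
Product: 19 target hemiketal, (2R,4R)
Conditions: Bu4NF, AcOH (1:1), THF, 0 °C to rt
Reagents that add atoms: none
Why: Fluoride-mediated Si–O cleavage (desilylation) of the silyl ketal, with acetic acid protonating the hemiketal alkoxide before it can open to the 4-ketone and lose C2 by retro-oxa-Michael ring opening; no bond to C2 or C4 is broken, so both centres are retained.

**Compound list**

1 | 2,4-dihydroxy-6-methoxyacetophenone | CC(=O)c1c(O)cc(O)cc1OC | starting material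
2 | prenyl bromide | CC(C)=CCBr | starting material
3 | 1-[2,4-dihydroxy-6-methoxy-3-(3-methylbut-2-en-1-yl)phenyl]ethan-1-one | CC(=O)c1c(O)c(CC=C(C)C)c(O)cc1OC | intermediate
4 | 3-chloro-3-methylbut-1-yne | CC(C)(Cl)C#C | starting material
5 | 1-[2-hydroxy-6-methoxy-3-(3-methylbut-2-en-1-yl)-4-(2-methylbut-3-yn-2-yloxy)phenyl]ethan-1-one | CC(=O)c1c(O)c(CC=C(C)C)c(OC(C)(C)C#C)cc1OC | intermediate
6 | 1-[2,4-dihydroxy-6-methoxy-5-(3-methylbuta-1,2-dien-1-yl)-3-(3-methylbut-2-en-1-yl)phenyl]ethan-1-one (ortho-allenylphenol) | CC(=O)c1c(O)c(CC=C(C)C)c(O)c(C=C=C(C)C)c1OC | intermediate (not isolated)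
7 | 1-[7-hydroxy-5-methoxy-2,2-dimethyl-8-(3-methylbut-2-en-1-yl)-2H-chromen-6-yl]ethan-1-one | CC(=O)c1c(O)c(CC=C(C)C)c2OC(C)(C)C=Cc2c1OC | intermediate
8 | (E)-3-(dimethylamino)-1-[7-hydroxy-5-methoxy-2,2-dimethyl-8-(3-methylbut-2-en-1-yl)-2H-chromen-6-yl]prop-2-en-1-one | CN(C)/C=C/C(=O)c1c(O)c(CC=C(C)C)c2OC(C)(C)C=Cc2c1OC | intermediate (not isolated)
9 | 5-methoxy-8,8-dimethyl-10-(3-methylbut-2-en-1-yl)-4H,8H-pyrano[3,2-g]chromen-4-one | COc1c2c(c(CC=C(C)C)c3c1C(=O)C=CO3)OC(C)(C)C=C2 | intermediate
10 | cyclohexane-1,3-dione | O=C1CCCC(=O)C1 | starting material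
11 | 3-(trimethylsilyloxy)cyclohex-2-en-1-one | C[Si](C)(C)OC1=CC(=O)CCC1 | intermediate
12 | 4-(tert-butyldimethylsilyloxy)-5-methoxy-8,8-dimethyl-10-(3-methylbut-2-en-1-yl)-8H-pyrano[3,2-g]chromen-1-ium trifluoromethanesulfonate | COc1c2C=CC(C)(C)Oc2c(CC=C(C)C)c2[o+]ccc(O[Si](C)(C)C(C)(C)C)c12.[O-]S(=O)(=O)C(F)(F)F | intermediate (not isolated)
13 | 2-[(2R)-4-(tert-butyldimethylsilyloxy)-5-methoxy-8,8-dimethyl-10-(3-methylbut-2-en-1-yl)-2H,8H-pyrano[3,2-g]chromen-2-yl]-3-hydroxycyclohex-2-en-1-one | COc1c2C=CC(C)(C)Oc2c(CC=C(C)C)c2O[C@H](C=C(O[Si](C)(C)C(C)(C)C)c12)C1=C(O)CCCC1=O | intermediate (not isolated)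
14 | (2R,4S)-bridged silyl ketal with 6'-oxo-tetrahydro ring B | COc1c2c(c(CC=C(C)C)c3c1[C@@]1(O[Si](C)(C)C(C)(C)C)C[C@@H](O3)C3=C(CCCC3=O)O1)OC(C)(C)C=C2 | intermediate
15 | 5'-(phenylselanyl) derivative of 14 (C5' epimers) | COc1c2c(c(CC=C(C)C)c3c1[C@@]1(O[Si](C)(C)C(C)(C)C)C[C@@H](O3)C3=C(CCC([Se]c4ccccc4)C3=O)O1)OC(C)(C)C=C2 | intermediate
16 | selenoxide of 15 | COc1c2c(c(CC=C(C)C)c3c1[C@@]1(O[Si](C)(C)C(C)(C)C)C[C@@H](O3)C3=C(CCC([Se](=O)c4ccccc4)C3=O)O1)OC(C)(C)C=C2 | intermediate (not isolated)
17 | (2R,4S)-silyl ketal with cyclohexa-2,5-dienone ring B | COc1c2c(c(CC=C(C)C)c3c1[C@@]1(O[Si](C)(C)C(C)(C)C)C[C@@H](O3)C3=C(CC=CC3=O)O1)OC(C)(C)C=C2 | intermediate (not isolated)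
18 | (2R,4S)-silyl ketal phenol (aromatic ring B, 6'-OH) | COc1c2c(c(CC=C(C)C)c3c1[C@@]1(O[Si](C)(C)C(C)(C)C)C[C@@H](O3)c3c(O)cccc3O1)OC(C)(C)C=C2 | intermediate
19 | CNP0170313.2, (2R,4R)-hemiketal | COc1c2c(c(CC=C(C)C)c3c1[C@@]1(O)C[C@@H](O3)c3c(O)cccc3O1)OC(C)(C)C=C2 | target

**Step count**

Total: 9 steps. Longest linear sequence: 8 steps (steps 1–4 and 6–9 from 1); step 5 is a one-step branch.

**Steps most likely to fail**

1. Step 6 (proposed new method). The push–pull silyl enol ether may add too slowly to the donor-stabilised cation. The C2–C1' bond may form with poor facial selectivity or revert before the ketal closes. The silyl enol ether may be desilylated instead of protonated at C3.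
Fallback by known chemistry, which brings in ring B as an aryl group and closes ring C by oxa-Michael addition: it sets out from 7 and returns at 19. 2,6-Dihydroxybenzaldehyde is protected with MeOCH2Cl and i-Pr2NEt to give 2,6-bis(methoxymethoxy)benzaldehyde F1. Claisen–Schmidt condensation of 7 with F1 (KOH, EtOH) should give the (E)-2'-hydroxychalcone F2. NaOAc in refluxing EtOH should close ring C to the racemic bis(methoxymethyl) flavanone F3. The enantiomers are parted by preparative chromatography on a cellulose tris(3,5-dimethylphenylcarbamate) phase to give the (2R)-flavanone F4, and the (2S) antipode is reopened to F2 by base and recycled. HCl (2 M aq) in THF removes both acetals to give the (2R)-2',6'-dihydroxyflavanone F5, in which O2' should add to the C4 ketone to give hemiketal 19, the bridge again fixing C4.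

2. Step 7. Electrophilic selenium may add to the prenyl and chromene double bonds, and deprotonation may occur at the γ-CH2 instead of the α'-CH2.
Fallback without electrophilic selenium: it sets out from 14 and returns at 18. The enolate from LiN(i-Pr)2 is trapped with Me3SiCl to give the trimethylsilyl dienol ether F6. Pd(OAc)2 in MeCN at rt (Saegusa–Ito dehydrosilylation) should give dienone 17, which tautomerises to 18. Either regiochemistry of enolisation leads to the same phenol after dehydrogenation.

3. Step 1. Site selectivity of the alkylation may be poor, with attack at C5 or at oxygen and with double prenylation, so that isolation of 3 becomes wasteful.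
Fallback with chelation-controlled regiochemistry: it sets out from 1 and 4 and returns at 3. O-Propargylation of 1 with 4 (DBU, CuCl2·2H2O cat., MeCN, 0 °C) should give the 4-(2-methylbut-3-yn-2-yl) ether F7. Semi-hydrogenation (H2, Pd on CaCO3 poisoned with Pb(OAc)2, quinoline, EtOAc) should give the 4-(2-methylbut-3-en-2-yl) ether F8. Aromatic Claisen rearrangement in PhNEt2 at 130 °C should then deliver the normal prenyl group to C3, because the hydrogen bond between the 2-OH and the acetyl group fixes the C3–C4 double-bond character.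

**Further compounds**

F1 | step 6 | 2,6-bis(methoxymethoxy)benzaldehyde | COCOc1cccc(OCOC)c1C=O
F2 | step 6 | (E)-3-[2,6-bis(methoxymethoxy)phenyl]-1-[7-hydroxy-5-methoxy-2,2-dimethyl-8-(3-methylbut-2-en-1-yl)-2H-chromen-6-yl]prop-2-en-1-one | COCOc1cccc(OCOC)c1/C=C/C(=O)c1c(O)c(CC=C(C)C)c2OC(C)(C)C=Cc2c1OC
F3 | step 6 | racemic 2-[2,6-bis(methoxymethoxy)phenyl]-5-methoxy-8-prenyl-6,7-(2,2-dimethylpyrano)chroman-4-one | COCOc1cccc(OCOC)c1C1CC(=O)c2c(OC)c3C=CC(C)(C)Oc3c(CC=C(C)C)c2O1
F4 | step 6 | (2R)-2-[2,6-bis(methoxymethoxy)phenyl]-5-methoxy-8-prenyl-6,7-(2,2-dimethylpyrano)chroman-4-one | COCOc1cccc(OCOC)c1[C@H]1CC(=O)c2c(OC)c3C=CC(C)(C)Oc3c(CC=C(C)C)c2O1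
F5 | step 6 | (2R)-2-(2,6-dihydroxyphenyl)-5-methoxy-8-prenyl-6,7-(2,2-dimethylpyrano)chroman-4-one (open keto form of 19) | Oc1cccc(O)c1[C@H]1CC(=O)c2c(OC)c3C=CC(C)(C)Oc3c(CC=C(C)C)c2O1
F6 | step 7 | 6'-(trimethylsilyloxy) cross-conjugated dienol ether of 14 | COc1c2c(c(CC=C(C)C)c3c1[C@@]1(O[Si](C)(C)C(C)(C)C)C[C@@H](O3)C3=C(CCC=C3O[Si](C)(C)C)O1)OC(C)(C)C=C2
F7 | step 1 | 1-[2-hydroxy-6-methoxy-4-(2-methylbut-3-yn-2-yloxy)phenyl]ethan-1-one | CC(=O)c1c(O)cc(OC(C)(C)C#C)cc1OC
F8 | step 1 | 1-[2-hydroxy-6-methoxy-4-(2-methylbut-3-en-2-yloxy)phenyl]ethan-1-one | CC(=O)c1c(O)cc(OC(C)(C)C=C)cc1OC
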